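**Plan**

1. Locants used below: ring A is C1–C5 and C10 (C4 carries the two methyls, C5 is the CH that bears the 3‑oxobutyl chain C6–C8 with methyl C17, C10 is the quaternary carbon with methyl C20 and acyl carbon C9); the long chain is C9, C11–C15 with a methyl on C13; the glycerol is sn‑1 to sn‑3.
2. Retrosynthesis: mask the sn‑3 OH as a benzyl ether and place a temporary carbonyl on C1; cut C10–C9 (aldol of a ring enolate with a C9 aldehyde), then C10–C20 (enolate methylation), then C2–C3 and C4–C5 together, so that ring A falls into isobutyraldehyde (C3, C4 and both C4 methyls) and an acyclic methyl enone (C2, C1, C10, C5 and chain C6–C8, C8 as dioxolane).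
3. Enabling feature: the quaternary C4(CH3)2 lies between the C5 stereocentre and C3H2, so C4/C3 are the α‑carbon and formyl carbon of isobutyraldehyde and C5–C10–C1–C2 are the β‑carbon, α‑carbon, carbonyl and methyl of an enone. The C1 carbonyl drives this Michael/aldol annulation, then makes C10 the only enolizable position for methylation and for the aldol that builds the quaternary centre, and is finally removed through its enol triflate.
4. Forward order: enone by cross‑metathesis, ring A by annulation, C20, side chain joined at C10, C1 deoxygenation, C8 and C9 ketones, final hydrogenation of the ring alkene and the benzyl ether.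
5. Stereochemistry: C5 from the chiral proline sulfonamide catalyst in the annulation; C10 from C5 (the electrophile enters anti to the C5 chain); C13 from (R)‑citronellic acid; glycerol C2 from benzyl (R)‑glycidyl ether.

Key step: step 3

Remark: the catalyst in step 3 is defined as the enantiomer whose hydrogen‑bond‑directed transition state delivers (S)‑8.

**Route**

Step 1
Reactants: 1 5‑hexen‑2‑one
Product: 2 2‑(but‑3‑en‑1‑yl)‑2‑methyl‑1,3‑dioxolane
Conditions: HOCH2CH2OH, TsOH·H2O (cat.), PhMe, reflux, Dean–Stark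
Reagents that add atoms: ethylene glycol, OCCO
Why: Acid‑catalysed ketalization with azeotropic removal of water masks the future C8 ketone, so that only one ketone can take part in the annulation and in the later enolate steps.

Step 2
Reactants: 2 2‑(but‑3‑en‑1‑yl)‑2‑methyl‑1,3‑dioxolane; 3 methyl vinyl ketone
Product: 4 (E)‑6‑(2‑methyl‑1,3‑dioxolan‑2‑yl)hex‑3‑en‑2‑one
Conditions: 3 (3 equiv), second‑generation Hoveyda–Grubbs catalyst RuCl2(H2IMes)(=CH‑C6H4‑2‑O‑i‑Pr) (3 mol%), CH2Cl2, 40 °C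
Reagents that add atoms: none
Why: Olefin cross‑metathesis of a terminal alkene with the electron‑poor partner methyl vinyl ketone favours the cross product and the E‑enone, with loss of ethylene.

Step 3
Reactants: 4 (E)‑6‑(2‑methyl‑1,3‑dioxolan‑2‑yl)hex‑3‑en‑2‑one; 5 isobutyraldehyde
Product: 8 (5S)‑4,4‑dimethyl‑5‑[2‑(2‑methyl‑1,3‑dioxolan‑2‑yl)ethyl]cyclohex‑2‑en‑1‑one, via Michael adduct 6 (not isolated), via ketol 7 (not isolated)
Conditions: 5 (3 equiv), N‑(4‑dodecylphenylsulfonyl)pyrrolidine‑2‑carboxamide (20 mol%, its enantiomer chosen for (S)‑8), 4 Å molecular sieves, ClCH2CH2Cl, 23 → 50 °C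
Reagents that add atoms: none
Why: The secondary amine condenses with isobutyraldehyde to a tetrasubstituted enamine whose nucleophilic carbon (C4) adds 1,4 to the enone, held by a hydrogen bond from the acidic sulfonamide N–H, and so forms C4–C5; the methyl ketone of the adduct then enolizes (as its enamine) toward the methyl group C2, attacks the neopentyl aldehyde C3 and loses water to form C2=C3. The closest known reaction type is the amine‑catalysed Michael/aldol condensation of α,α‑disubstituted aldehydes with vinyl ketones (Robinson‑type annulation, Yamada–Otani condensation), including its enantioselective proline sulfonamide‑catalysed form. Ring A is closed by a 6‑(enolendo)‑exo‑trig aldol addition followed by E1cB dehydration. The only new stereocentre, C5, is set in the Michael step under catalyst control, the pyrrolidine stereocentre deciding on which face of the E‑enone the enamine carbon arrives. The step needs 1,4‑ over 1,2‑addition and a single mode of closure: closure through C10 would give a four‑membered ring, the aldehyde has no α‑hydrogen after the Michael step and can act only as acceptor, and the second ketone (C8) is masked as its dioxolane.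

Step 4
Reactants: 8 (5S)‑4,4‑dimethyl‑5‑[2‑(2‑methyl‑1,3‑dioxolan‑2‑yl)ethyl]cyclohex‑2‑en‑1‑one
Product: 10 (5S,6S)‑4,4,6‑trimethyl‑5‑[2‑(2‑methyl‑1,3‑dioxolan‑2‑yl)ethyl]cyclohex‑2‑en‑1‑one (5,6‑trans shown; the C6 epimer serves equally), via lithium dienolate 9 (not isolated)
Conditions: LiN(i‑Pr)2, THF, −78 °C; MeI, −78 → −20 °C
Reagents that add atoms: iodomethane, CI
Why: Kinetic deprotonation can occur only at C10 because C4 bears no hydrogen, and SN2 methylation of the cross‑conjugated lithium enolate installs C20; the configuration at C10 is of no consequence here since this centre is enolized again in step 8.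

Step 5
Reactants: 11 (R)‑citronellic acid; 12 benzyl (R)‑glycidyl ether
Product: 13 (2S)‑3‑(benzyloxy)‑2‑hydroxypropyl (3R)‑3,7‑dimethyloct‑6‑enoate
Conditions: Bu4NBr (5 mol%), neat, 90 °C
Reagents that add atoms: none
Why: Halide‑catalysed ring opening of the terminal epoxide by the carboxylic acid takes place at the unhindered CH2 (SN2), so the primary ester forms regioselectively and the glycerol stereocentre is not touched.

Step 6
Reactants: 13 (2S)‑3‑(benzyloxy)‑2‑hydroxypropyl (3R)‑3,7‑dimethyloct‑6‑enoate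
Product: 14 (2S)‑2‑acetoxy‑3‑(benzyloxy)propyl (3R)‑3,7‑dimethyloct‑6‑enoate
Conditions: Ac2O, pyridine, DMAP (cat.), CH2Cl2, 0 → 23 °C
Reagents that add atoms: acetic anhydride, CC(=O)OC(C)=O
Why: DMAP‑catalysed acetylation fixes the sn‑2 acetate at once, after which no free hydroxyl is left in the glycerol unit to allow acyl migration.

Step 7
Reactants: 14 (2S)‑2‑acetoxy‑3‑(benzyloxy)propyl (3R)‑3,7‑dimethyloct‑6‑enoate
Product: 16 (2S)‑2‑acetoxy‑3‑(benzyloxy)propyl (3R)‑3‑methyl‑6‑oxohexanoate, via ozonide 15 (not isolated)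
Conditions: O3, CH2Cl2, −78 °C; PPh3, −78 → 23 °C
Reagents that add atoms: ozone, [O-][O+]=O
Why: Ozonolysis (Criegee mechanism) with reductive work‑up cleaves the electron‑rich trisubstituted alkene to the C9 aldehyde, and C13 is not α to the new carbonyl and keeps its configuration.

Step 8
Reactants: 10 (5S,6S)‑4,4,6‑trimethyl‑5‑[2‑(2‑methyl‑1,3‑dioxolan‑2‑yl)ethyl]cyclohex‑2‑en‑1‑one; 16 (2S)‑2‑acetoxy‑3‑(benzyloxy)propyl (3R)‑3‑methyl‑6‑oxohexanoate
Product: 19 (2S)‑2‑acetoxy‑3‑(benzyloxy)propyl (3R,6RS)‑3‑methyl‑6‑[(1R,6R)‑1,5,5‑trimethyl‑6‑[2‑(2‑methyl‑1,3‑dioxolan‑2‑yl)ethyl]‑2‑oxocyclohex‑3‑en‑1‑yl]‑6‑(triethylsilyloxy)hexanoate, via lithium dienolate 17 (not isolated), via lithium aldolate 18 (not isolated)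
Conditions: LiN(i‑Pr)2, THF, −78 → −40 °C; 16, −78 °C; Et3SiOTf, 2,6‑lutidine, −78 → −40 °C
Reagents that add atoms: triethylsilyl trifluoromethanesulfonate, CC[Si](CC)(CC)OS(=O)(=O)C(F)(F)F
Why: Deprotonation at C10 (the only α‑hydrogen) gives the tetrasubstituted lithium dienolate, whose aldol addition to the aldehyde should form C10–C9 on the face anti to the pseudoaxial C5 chain, placing the acyl carbon trans to that chain and C20 cis to it as in the target, and the aldolate is silylated in the same flask so that it cannot revert by retro‑aldol cleavage in step 9 (the C9 carbinol configuration is of no consequence).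

Step 9
Reactants: 19 the silyl‑protected aldol enone from step 8
Product: 21 (2S)‑2‑acetoxy‑3‑(benzyloxy)propyl (3R,6RS)‑3‑methyl‑6‑[(1R,6R)‑1,5,5‑trimethyl‑6‑[2‑(2‑methyl‑1,3‑dioxolan‑2‑yl)ethyl]‑2‑(trifluoromethylsulfonyloxy)cyclohex‑2‑en‑1‑yl]‑6‑(triethylsilyloxy)hexanoate, via lithium enolate 20 (not isolated)
Conditions: LiBH(s‑Bu)3 (L‑Selectride), THF, −78 °C; Comins' reagent, −78 → −20 °C
Reagents that add atoms: Comins' reagent, N‑(5‑chloropyridin‑2‑yl)‑bis(trifluoromethanesulfonimide), Clc1ccc(nc1)N(S(=O)(=O)C(F)(F)F)S(=O)(=O)C(F)(F)F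
Why: Conjugate reduction of the enone by the bulky hydride (1,2‑attack is blocked by the quaternary C10) gives the C1–C2 enolate regiospecifically, and O‑triflation of this enolate turns the helper carbonyl into a leaving group while the esters are inert at this temperature.

Step 10
Reactants: 21 the enol triflate from step 9
Product: 22 (2S)‑2‑acetoxy‑3‑(benzyloxy)propyl (3R,6RS)‑3‑methyl‑6‑[(1R,6R)‑1,5,5‑trimethyl‑6‑[2‑(2‑methyl‑1,3‑dioxolan‑2‑yl)ethyl]cyclohex‑2‑en‑1‑yl]‑6‑(triethylsilyloxy)hexanoate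
Conditions: Pd(OAc)2 (5 mol%), PPh3, HCO2H, Bu3N, DMF, 60 °C
Reagents that add atoms: none
Why: Palladium‑catalysed formate reduction of the enol triflate (oxidative addition of zerovalent palladium, exchange for formate, loss of CO2 and C–H reductive elimination) removes the C1 oxygen and leaves a C1=C2 alkene, without touching the benzyl ether, the esters or the silyl ether.

Step 11
Reactants: 22 the cyclohexene from step 10
Product: 23 (2S)‑2‑acetoxy‑3‑(benzyloxy)propyl (3R,6RS)‑6‑hydroxy‑3‑methyl‑6‑[(1R,6R)‑1,5,5‑trimethyl‑6‑(3‑oxobutyl)cyclohex‑2‑en‑1‑yl]hexanoate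
Conditions: HCl (1 M aq), THF, 23 °C
Reagents that add atoms: water, O
Why: Mild acid hydrolysis cleaves the dioxolane (freeing the C8 methyl ketone) and the triethylsilyl ether in one operation, while the two esters survive and the acetate has no neighbouring hydroxyl to migrate to.

Step 12
Reactants: 23 the hydroxy ketone from step 11
Product: 24 (2S)‑2‑acetoxy‑3‑(benzyloxy)propyl (3R)‑3‑methyl‑6‑oxo‑6‑[(1R,6R)‑1,5,5‑trimethyl‑6‑(3‑oxobutyl)cyclohex‑2‑en‑1‑yl]hexanoate
Conditions: Dess–Martin periodinane, CH2Cl2, 23 °C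
Reagents that add atoms: none
Why: Dess–Martin oxidation converts both C9 carbinol epimers into the single C9 ketone under neutral conditions, and the quaternary C10 cannot epimerize or let the alkene move into conjugation.

Step 13
Reactants: 24 the benzyl‑protected diketone from step 12
Product: 25 (2S)‑2‑acetoxy‑3‑hydroxypropyl (3R)‑3‑methyl‑6‑oxo‑6‑[(1R,2R)‑1,3,3‑trimethyl‑2‑(3‑oxobutyl)cyclohexyl]hexanoate (target)
Conditions: H2 (1 atm), Pd/C, EtOAc, 23 °C
Reagents that add atoms: none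
Why: Heterogeneous catalytic hydrogenation saturates the C1=C2 alkene and hydrogenolyses the benzyl ether in one neutral operation, which leaves the aliphatic ketones untouched and gives the sn‑2 acetate the least chance to migrate to the freed sn‑3 hydroxyl.

**Compound list**

1 | 5‑hexen‑2‑one | C=CCCC(C)=O | starting material
2 | 2‑(but‑3‑en‑1‑yl)‑2‑methyl‑1,3‑dioxolane | C=CCCC1(C)OCCO1 | intermediate
3 | methyl vinyl ketone | CC(=O)C=C | starting material
4 | (E)‑6‑(2‑methyl‑1,3‑dioxolan‑2‑yl)hex‑3‑en‑2‑one | CC(=O)/C=C/CCC1(C)OCCO1 | intermediate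
5 | isobutyraldehyde | CC(C)C=O | starting material
6 | (3S)‑2,2‑dimethyl‑3‑[2‑(2‑methyl‑1,3‑dioxolan‑2‑yl)ethyl]‑5‑oxohexanal (Michael adduct) | CC1(OCCO1)CC[C@H](C(C)(C)C=O)CC(C)=O | intermediate
7 | (5S)‑3‑hydroxy‑4,4‑dimethyl‑5‑[2‑(2‑methyl‑1,3‑dioxolan‑2‑yl)ethyl]cyclohexan‑1‑one (ketol, carbinol epimers) | CC1(OCCO1)CC[C@@H]2C(C)(C)C(O)CC(=O)C2 | intermediate
8 | (5S)‑4,4‑dimethyl‑5‑[2‑(2‑methyl‑1,3‑dioxolan‑2‑yl)ethyl]cyclohex‑2‑en‑1‑one | CC1(OCCO1)CC[C@@H]2C(C)(C)C=CC(=O)C2 | intermediate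
9 | lithium dienolate of 8 (O–Li on C1, C1=C10) | CC1(OCCO1)CC[C@@H]2C(C)(C)C=CC(O[Li])=C2 | intermediate
10 | (5S,6S)‑4,4,6‑trimethyl‑5‑[2‑(2‑methyl‑1,3‑dioxolan‑2‑yl)ethyl]cyclohex‑2‑en‑1‑one | CC1(OCCO1)CC[C@@H]2C(C)(C)C=CC(=O)[C@H]2C | intermediate
11 | (R)‑citronellic acid, (3R)‑3,7‑dimethyloct‑6‑enoic acid | CC(C)=CCC[C@@H](C)CC(=O)O | starting material
12 | benzyl (R)‑glycidyl ether | C(OCc1ccccc1)[C@H]1CO1 | starting material
13 | (2S)‑3‑(benzyloxy)‑2‑hydroxypropyl (3R)‑3,7‑dimethyloct‑6‑enoate | CC(C)=CCC[C@@H](C)CC(=O)OC[C@H](COCc1ccccc1)O | intermediate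
14 | (2S)‑2‑acetoxy‑3‑(benzyloxy)propyl (3R)‑3,7‑dimethyloct‑6‑enoate | CC(C)=CCC[C@@H](C)CC(=O)OC[C@H](COCc1ccccc1)OC(C)=O | intermediate
15 | secondary ozonide of 14 (3,3‑dimethyl‑1,2,4‑trioxolane carrying the ester chain on C5, ring carbon epimers) | CC1(C)OOC(CC[C@@H](C)CC(=O)OC[C@H](COCc2ccccc2)OC(C)=O)O1 | intermediate
16 | (2S)‑2‑acetoxy‑3‑(benzyloxy)propyl (3R)‑3‑methyl‑6‑oxohexanoate | O=CCC[C@@H](C)CC(=O)OC[C@H](COCc1ccccc1)OC(C)=O | intermediate
17 | lithium dienolate of 10 (O–Li on C1, C1=C10, C5 unchanged) | CC1(OCCO1)CC[C@@H]2C(C)(C)C=CC(O[Li])=C2C | intermediate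
18 | lithium aldolate (lithium alkoxide at C9 of the aldol of 17 with 16, C9 epimers) | CC1(OCCO1)CC[C@@H]2C(C)(C)C=CC(=O)[C@@]2(C)C(O[Li])CC[C@@H](C)CC(=O)OC[C@H](COCc3ccccc3)OC(C)=O | intermediate
19 | (2S)‑2‑acetoxy‑3‑(benzyloxy)propyl (3R,6RS)‑3‑methyl‑6‑[(1R,6R)‑1,5,5‑trimethyl‑6‑[2‑(2‑methyl‑1,3‑dioxolan‑2‑yl)ethyl]‑2‑oxocyclohex‑3‑en‑1‑yl]‑6‑(triethylsilyloxy)hexanoate | CC1(OCCO1)CC[C@@H]2C(C)(C)C=CC(=O)[C@@]2(C)C(O[Si](CC)(CC)CC)CC[C@@H](C)CC(=O)OC[C@H](COCc3ccccc3)OC(C)=O | intermediate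
20 | lithium enolate from conjugate reduction of 19 (O–Li on C1, C1=C2) | CC1(OCCO1)CC[C@@H]2C(C)(C)CC=C(O[Li])[C@@]2(C)C(O[Si](CC)(CC)CC)CC[C@@H](C)CC(=O)OC[C@H](COCc3ccccc3)OC(C)=O | intermediate
21 | enol triflate: (2S)‑2‑acetoxy‑3‑(benzyloxy)propyl (3R,6RS)‑3‑methyl‑6‑[(1R,6R)‑1,5,5‑trimethyl‑6‑[2‑(2‑methyl‑1,3‑dioxolan‑2‑yl)ethyl]‑2‑(trifluoromethylsulfonyloxy)cyclohex‑2‑en‑1‑yl]‑6‑(triethylsilyloxy)hexanoate | CC1(OCCO1)CC[C@@H]2C(C)(C)CC=C(OS(=O)(=O)C(F)(F)F)[C@@]2(C)C(O[Si](CC)(CC)CC)CC[C@@H](C)CC(=O)OC[C@H](COCc3ccccc3)OC(C)=O | intermediate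
22 | (2S)‑2‑acetoxy‑3‑(benzyloxy)propyl (3R,6RS)‑3‑methyl‑6‑[(1R,6R)‑1,5,5‑trimethyl‑6‑[2‑(2‑methyl‑1,3‑dioxolan‑2‑yl)ethyl]cyclohex‑2‑en‑1‑yl]‑6‑(triethylsilyloxy)hexanoate | CC1(OCCO1)CC[C@@H]2C(C)(C)CC=C[C@@]2(C)C(O[Si](CC)(CC)CC)CC[C@@H](C)CC(=O)OC[C@H](COCc3ccccc3)OC(C)=O | intermediate
23 | (2S)‑2‑acetoxy‑3‑(benzyloxy)propyl (3R,6RS)‑6‑hydroxy‑3‑methyl‑6‑[(1R,6R)‑1,5,5‑trimethyl‑6‑(3‑oxobutyl)cyclohex‑2‑en‑1‑yl]hexanoate | CC(=O)CC[C@@H]1C(C)(C)CC=C[C@@]1(C)C(O)CC[C@@H](C)CC(=O)OC[C@H](COCc2ccccc2)OC(C)=O | intermediate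
24 | (2S)‑2‑acetoxy‑3‑(benzyloxy)propyl (3R)‑3‑methyl‑6‑oxo‑6‑[(1R,6R)‑1,5,5‑trimethyl‑6‑(3‑oxobutyl)cyclohex‑2‑en‑1‑yl]hexanoate | CC(=O)CC[C@@H]1C(C)(C)CC=C[C@@]1(C)C(=O)CC[C@@H](C)CC(=O)OC[C@H](COCc2ccccc2)OC(C)=O | intermediate
25 | (2S)‑2‑acetoxy‑3‑hydroxypropyl (3R)‑3‑methyl‑6‑oxo‑6‑[(1R,2R)‑1,3,3‑trimethyl‑2‑(3‑oxobutyl)cyclohexyl]hexanoate | CC(=O)CC[C@@H]1C(C)(C)CCC[C@@]1(C)C(=O)CC[C@@H](C)CC(=O)OC[C@H](CO)OC(C)=O | target

**Step count**

Total: 13 steps. Longest linear sequence: 10 steps (steps 1–4, then 8–13); steps 5–7 make the side‑chain aldehyde in parallel.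

**Steps most likely to fail**

Step 3. The hindered enamine may add only slowly to the β‑alkyl enone, or face selection at C5 may be weak, so that little or nearly racemic material reaches step 4. The fallback separates ring formation from the stereocentre. It sets out from 5 and 3, which undergo the same Michael/aldol annulation (pyrrolidine enamine, then aqueous acid) without creating any stereocentre and give 4,4‑dimethylcyclohex‑2‑en‑1‑one F1. Dehydrogenation with IBX in DMSO gives the symmetrical 4,4‑dimethylcyclohexa‑2,5‑dien‑1‑one F2. Commercial 2‑(2‑bromoethyl)‑2‑methyl‑1,3‑dioxolane is turned with Mg into [2‑(2‑methyl‑1,3‑dioxolan‑2‑yl)ethyl]magnesium bromide F3 and with ZnCl2 into bis[2‑(2‑methyl‑1,3‑dioxolan‑2‑yl)ethyl]zinc F4. Cu(OTf)2 with a BINOL‑derived phosphoramidite ligand then catalyses the enantioselective conjugate addition of F4 to F2; this desymmetrization forms the C5–C6 bond, sets C5, and comes back to the route at 8.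

Step 8. The aldehyde may add to the wrong face of the tetrasubstituted dienolate, because the axial C4 methyl shields the face anti to the C5 chain, or proton transfer from the enolizable aldehyde may outrun C–C bond formation.

Step 9. The hydride may add 1,2 to the carbonyl or fail to reach C3 beside the quaternary C4, and the enolate may be acylated by an ester before it is triflated. The fallback uncouples reduction from enolization. It sets out from 19: hydrogenation of the C2=C3 bond with H2 and RhCl(PPh3)3 in benzene, which leaves the benzyl ether alone, gives the saturated 2‑oxocyclohexyl ketone F5, which has α‑hydrogens only at C2. KN(SiMe3)2 in THF at −78 °C gives the potassium enolate F6, which is trapped by Comins' reagent and comes back to the route at 21.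

**Further compounds**

F1 | step 3 | 4,4‑dimethylcyclohex‑2‑en‑1‑one | CC1(C)CCC(=O)C=C1
F2 | step 3 | 4,4‑dimethylcyclohexa‑2,5‑dien‑1‑one | CC1(C)C=CC(=O)C=C1
F3 | step 3 | [2‑(2‑methyl‑1,3‑dioxolan‑2‑yl)ethyl]magnesium bromide | CC1(CC[Mg]Br)OCCO1
F4 | step 3 | bis[2‑(2‑methyl‑1,3‑dioxolan‑2‑yl)ethyl]zinc | CC1(CC[Zn]CCC2(C)OCCO2)OCCO1
F5 | step 9 | (2S)‑2‑acetoxy‑3‑(benzyloxy)propyl (3R,6RS)‑3‑methyl‑6‑[(1R,2R)‑1,3,3‑trimethyl‑2‑[2‑(2‑methyl‑1,3‑dioxolan‑2‑yl)ethyl]‑6‑oxocyclohexyl]‑6‑(triethylsilyloxy)hexanoate | CC1(OCCO1)CC[C@@H]2C(C)(C)CCC(=O)[C@@]2(C)C(O[Si](CC)(CC)CC)CC[C@@H](C)CC(=O)OC[C@H](COCc3ccccc3)OC(C)=O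
F6 | step 9 | potassium enolate of F5 (O–K on C1, C1=C2) | CC1(OCCO1)CC[C@@H]2C(C)(C)CC=C(O[K])[C@@]2(C)C(O[Si](CC)(CC)CC)CC[C@@H](C)CC(=O)OC[C@H](COCc3ccccc3)OC(C)=O
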